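**Plan**

1. Retrosynthesis (target numbering: C1 ketone, C2=C3, C4=C15, C5–OH, C6–O lactone, C7, C8 ester, C9, C10–Me, C11=C13, C12): cut the C12–O6 lactone and the C8 ester, take the furanone back to a C1 vinyl bromide, re-draw a C4–C8 bond (reverse Grob), then cut C7–C8 (zinc allylation), C4–C5 (aldol) and C3–C4/C9–C10 ((4+3) cycloaddition).
2. Enabling feature: a C4–C8 bond would turn the ether-bridged cyclodecane (C1–C10, oxygen between C3 and C10) into an 8-oxabicyclo[3.2.1]octene (C3, C4, C8, C9, C10, C1, C2, O) carrying a cis-fused cyclopentane C4–C5–C6–C7–C8. With an oxide on C8 and a nucleofuge on C15, that one bond can be cut again to leave exactly C8=O and C4=C15.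
3. Forward order: furan plus oxyallyl cation gives the oxabicycle; C4 methylenation and iodide addition/aldol attach C15 and the C5–C7 chain; zinc closure makes the cyclopentane; the fragmentation merges the five- and seven-membered carbocycles into the ten-membered ring; furanone and lactone are finished last.
4. Stereochemistry: C6 from (S)-glyceraldehyde acetonide; C5 by Felkin–Anh aldol addition, which also selects the 10R enantiomer of the racemic bicycle; C7 by the cyclic zinc transition state; C8 by hydride attack from outside the ring; C4 and C8 of the tricycle are erased in the fragmentation.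

Key step: step 14

Remark on the chemistry: C15 carries iodide as the nucleofuge (it arrives with the regiospecific enolate) and C1 is carried as a vinyl bromide until the end. Compounds 4 to 8 and 16 are racemic and are drawn as the enantiomer that is carried on. In the bicyclic ketones, C4 of the target is C4 of the systematic name, C8 is the ketone carbon C3 and C10 is the methyl-bearing bridgehead C1.

Step 1
Reactants: 1 3-bromofuran
Product: 2 3-bromo-2-methylfuran
Conditions: LiN(iPr)2, THF, −78 °C; MeI, −78 → 25 °C
Reagents that add atoms: iodomethane CI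
Why: Lithiation of 3-bromofuran with the amide base occurs at C2, between the ring oxygen and the bromine, and the 2-lithiofuran is methylated in a standard furan α-lithiation/alkylation.

Step 2
Reactants: 2 3-bromo-2-methylfuran; 3 1,1,3,3-tetrabromoacetone
Product: 5 rac-(1R,5S)-7-bromo-1-methyl-8-oxabicyclo[3.2.1]oct-6-en-3-one, via tribromo cycloadduct 4 (not isolated)
Conditions: Zn, B(OEt)3, THF, 25 °C; then Zn–Cu couple, NH4Cl, MeOH, 25 °C
Reagents that add atoms: none
Why: The zinc-generated oxyallyl cation adds across C2/C5 of the furan in a (4+3) cycloaddition and the two α-bromines are then removed reductively while the vinylic bromide is inert; the symmetric three-carbon partner leaves no regiochemical question, and the bridgeheads C10 and C3 form cis as a racemate.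

Step 3
Reactants: 5 rac-7-bromo-1-methyl-8-oxabicyclo[3.2.1]oct-6-en-3-one
Product: 8 rac-7-bromo-1-methyl-4-methylidene-8-oxabicyclo[3.2.1]oct-6-en-3-one, via Mannich base 6 (not isolated), via trimethylammonium iodide 7 (not isolated)
Conditions: LiN(iPr)2, THF, −78 °C; CH2=NMe2+ I−, −78 → 0 °C; MeI, CH2Cl2, 25 °C; aq. NaHCO3, CH2Cl2, 25 °C
Reagents that add atoms: dimethylmethyleneiminium iodide C=[N+](C)C.[I-]
Why: Kinetic deprotonation should prefer the C4 methylene next to the C3–H bridgehead over the C9 methylene shielded by the methyl on quaternary C10, and Mannich reaction of the enolate followed by quaternisation and β-elimination is the standard α-methylenation of a ketone.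

Step 4
Reactants: 9 (S)-glyceraldehyde acetonide; 10 methyl acrylate
Product: 11 methyl 2-{[(4S)-2,2-dimethyl-1,3-dioxolan-4-yl](hydroxy)methyl}prop-2-enoate (both carbinol epimers)
Conditions: DABCO (cat.), dioxane/H2O, 25 °C
Reagents that add atoms: none
Why: Morita–Baylis–Hillman reaction of an α-alkoxy aldehyde with an acrylate; the new carbinol centre becomes trigonal in the next step, so its configuration is irrelevant, and the dioxolane centre (future C6) is kept.

Step 5
Reactants: 11 Baylis–Hillman adduct
Product: 12 methyl (2Z)-2-(bromomethyl)-3-[(4R)-2,2-dimethyl-1,3-dioxolan-4-yl]prop-2-enoate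
Conditions: NBS, Me2S, CH2Cl2, 0 → 25 °C
Reagents that add atoms: N-bromosuccinimide O=C1CCC(=O)N1Br
Why: The bromosulfonium reagent activates the allylic alcohol and bromide returns by SN2' attack, the standard conversion of Baylis–Hillman alcohols into the thermodynamically preferred (Z)-2-(bromomethyl)enoates.

Step 6
Reactants: 12 bromo enoate acetonide
Product: 13 methyl (2Z,4R)-2-(bromomethyl)-4,5-dihydroxypent-2-enoate
Conditions: AcOH/H2O 4:1, 25 °C
Reagents that add atoms: none
Why: Acid-catalysed acetal hydrolysis, which the allylic bromide and ester survive; the diol is silylated at once because base would close it onto the bromomethyl group.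

Step 7
Reactants: 13 bromo enoate diol
Product: 14 methyl (2Z,4R)-2-(bromomethyl)-4,5-bis(triethylsilyloxy)pent-2-enoate
Conditions: Et3SiOTf, 2,6-lutidine, CH2Cl2, −78 °C
Reagents that add atoms: triethylsilyl trifluoromethanesulfonate CC[Si](CC)(CC)OS(=O)(=O)C(F)(F)F
Why: Silyl triflate with the hindered, non-nucleophilic pyridine base silylates both hydroxyls at low temperature without displacing the reactive allylic bromide (standard silyl ether formation).

Step 8
Reactants: 14 bis-silyl ether
Product: 15 methyl (2Z,4R)-2-(bromomethyl)-5-oxo-4-(triethylsilyloxy)pent-2-enoate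
Conditions: (COCl)2, DMSO, CH2Cl2, −78 → −30 °C; iPr2NEt, −78 → 0 °C
Reagents that add atoms: none
Why: Under Swern conditions a primary triethylsilyl ether is cleaved and oxidised in one operation while the secondary one stays, so the α-silyloxy aldehyde is reached without a free hydroxy aldehyde; the hindered amine at low temperature limits epimerisation at C6.

Step 9
Reactants: 8 rac-methylidene ketone; 15 (R)-α-silyloxy aldehyde
Product: 17 C4-quaternary aldol adduct (C15 iodide; 5-hydroxy; 6-triethylsilyloxy), via iodomethyl silyl enol ether 16 (not isolated)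
Conditions: Me3SiI (1.0 equiv), CH2Cl2, −78 °C; then 15 (0.55 equiv), BF3·OEt2, −78 °C; aqueous work-up
Reagents that add atoms: iodotrimethylsilane C[Si](C)(C)I
Why: Conjugate addition of the silyl iodide gives the tetrasubstituted silyl enol ether regiospecifically, and this adds to the BF3-bound aldehyde in a Mukaiyama aldol from the face of the bridging oxygen, so the new chain is axial on C4 and CH2I equatorial; in the open transition state the complexed carbonyl oxygen is turned away from the silyloxy group and the aldehyde hydrogen, not the chain, lies over the bicycle, Felkin–Anh control by the C6 silyloxy group fixes C5, and only the 10R enantiomer of 8 satisfies both demands, so the limiting aldehyde should select it.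

Step 10
Reactants: 17 aldol adduct
Product: 18 C5 tert-butyldimethylsilyl ether of 17
Conditions: tBuMe2SiOTf, 2,6-lutidine, CH2Cl2, −78 → 0 °C
Reagents that add atoms: tert-butyldimethylsilyl trifluoromethanesulfonate CC(C)(C)[Si](C)(C)OS(=O)(=O)C(F)(F)F
Why: Standard silylation of a hindered secondary alcohol; O5 must be capped so that it cannot act as a second alkoxide in the fragmentation and stays masked during the later oxidation at C12.

Step 11
Reactants: 18 keto allylic bromide
Product: 19 tricyclic C8 tertiary alcohol with the C7 methyl acrylate side chain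
Conditions: Zn dust, THF/sat. aq. NH4Cl, 0 → 25 °C, high dilution
Reagents that add atoms: none
Why: Intramolecular Barbier allylation: zinc inserts only into the allylic bromide, and the allylzinc attacks the C8 ketone through its γ-carbon C7 in a six-membered chair transition state from the equatorial side that the axial C5 tether can reach (5-exo closure), giving the cis-fused cyclopentane with the C8 hydroxyl axial and C11 cis to it, which is the target configuration at C7.

Step 12
Reactants: 19 hydroxy acrylate
Product: 20 C8,C12 diol (2-substituted allylic alcohol at C12)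
Conditions: iBu2AlH, CH2Cl2, −78 °C; aq. potassium sodium tartrate
Reagents that add atoms: none
Why: The aluminium hydride reduces the acrylate 1,2 to the allylic alcohol at low temperature (standard ester reduction), leaving silyl ethers, the neopentyl iodide and the vinyl bromide untouched.

Step 13
Reactants: 20 diol
Product: 21 tricyclic C8 tertiary alcohol C15 iodide (fragmentation precursor; 5-OSiMe2tBu, 6-OSiEt3, 12-OSiEt3)
Conditions: Et3SiCl, imidazole, CH2Cl2, 0 °C
Reagents that add atoms: chlorotriethylsilane CC[Si](Cl)(CC)CC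
Why: Standard selective silylation of the primary allylic hydroxyl; the tertiary C8 hydroxyl, flanked by quaternary C4 and branched C7, is too hindered to react.

Step 14
Reactants: 21 tricyclic C8 tertiary alcohol C15 iodide
Product: 22 C8-keto oxygen-bridged cyclodecadiene with C4=C15 methylene (C1 vinyl bromide)
Conditions: KOtBu (1.05 equiv), THF, −40 → 0 °C; AcOH quench
Reagents that add atoms: none
Why: KOtBu deprotonates the tertiary C8 hydroxyl, and the alkoxide lone pair forms the C8 carbonyl while the C4–C8 σ bond, antiperiplanar to C15–I in the reactive rotamer of the freely rotating iodomethyl group, breaks and iodide leaves, so C4=C15 forms in one concerted heterolytic step. The closest known reaction type is the Grob fragmentation of γ-halo or γ-sulfonyloxy alkoxides of fused bicycles to medium-ring keto-alkenes. No ring is closed: the ten-membered carbocycle appears because the bond shared by the cyclopentane and the seven-membered carbocycle of the oxabicycle is cut, so no macrocyclisation is needed. No stereocentre is made; C4 and C8 become trigonal and C5, C6, C7 and C10 are untouched. The selectivity needed is fragmentation over 4-exo-tet oxetane closure by the same alkoxide and over reaction of any other oxygen; it is secured by the strain of the propellane that oxetane closure across the C4–C8 bond would create, by carbonyl formation and relief of ring-fusion strain that drive the cleavage, and by the silyl cap on O5. One equivalent of base at low temperature and the acidic quench should keep the new β-silyloxy ketone from enolising towards C7.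

Step 15
Reactants: 22 C8 ketone
Product: 23 (8R)-C8 alcohol
Conditions: NaBH4, MeOH/THF, −40 °C
Reagents that add atoms: none
Why: Borohydride reduction in which hydride should reach the C8 carbonyl from outside the ten-membered ring, the inner face being covered by the transannular C4 methylene that was bonded to C8 before the fragmentation; this places the hydroxyl as in the target (8R).

Step 16
Reactants: 23 C8 alcohol
Product: 24 C8 2-methylpropanoate
Conditions: (iPrCO)2O, Et3N, DMAP (cat.), CH2Cl2, 25 °C
Reagents that add atoms: 2-methylpropanoic anhydride CC(C)C(=O)OC(=O)C(C)C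
Why: DMAP-catalysed acylation of the only free hydroxyl with the anhydride (standard esterification).

Step 17
Reactants: 24 C1 vinyl bromide
Product: 25 C1 alkenyl pinacol boronate
Conditions: B2pin2, PdCl2(dppf) (cat.), KOAc, dioxane, 80 °C
Reagents that add atoms: bis(pinacolato)diboron CC1(C)OB(OC1(C)C)B1OC(C)(C)C(C)(C)O1
Why: Miyaura borylation: oxidative addition of zerovalent palladium into the C1–Br bond, acetate-assisted transmetalation and reductive elimination; ester, silyl ethers and the isolated alkenes are tolerated.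

Step 18
Reactants: 25 alkenyl boronate
Product: 26 C1 ketone (C2 methylene)
Conditions: H2O2, NaH2PO4/Na2HPO4 buffer (pH 7), THF, 0 °C
Reagents that add atoms: hydrogen peroxide OO
Why: Standard oxidation of a carbon–boron bond; the alkenyl boronate gives the enol and hence the C1 ketone, and the neutral buffer spares the ester.

Step 19
Reactants: 26 C1 ketone
Product: 28 3(2H)-furanone (C1=O; C2=C3), via trimethylsilyl enol ether 27 (not isolated)
Conditions: Me3SiOTf, Et3N, CH2Cl2, −78 → 0 °C; then Pd(OAc)2 (1.1 equiv), MeCN, 25 °C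
Reagents that add atoms: none
Why: Soft enolisation can only go towards C2 because C10 is quaternary, and Saegusa–Ito oxidation of the silyl enol ether by divalent palladium with β-hydride loss from C3 gives the furanone; the C2=C3 bond is possible now that C3 no longer sits at the bridgehead of a small bicycle.

Step 20
Reactants: 28 tris-silyl ether
Product: 29 C6,C12 diol (O5 still silylated)
Conditions: PPTS (cat.), MeOH, 0 °C
Reagents that add atoms: none
Why: Acid-catalysed methanolysis removes the two triethylsilyl ethers (primary allylic and secondary) and leaves the hindered tert-butyldimethylsilyl ether at C5 (standard selective desilylation).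

Step 21
Reactants: 29 C6,C12 diol
Product: 32 α-methylene γ-lactone (12,6-olide; O5 silylated), via hydroxy enal 30 (not isolated), via lactol 31 (not isolated)
Conditions: TEMPO (cat.), PhI(OAc)2, CH2Cl2, 25 °C
Reagents that add atoms: none
Why: Oxoammonium oxidation of the primary allylic alcohol gives the enal, the cis C6 hydroxyl closes the lactol and a second oxidation gives the lactone (oxidative lactonisation of a 1,4-diol); O5 is protected, so only C12 is oxidised.

Step 22
Reactants: 32 O5-silyl lactone
Product: 33 target CNP0384113.1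
Conditions: HF·pyridine, pyridine, THF, 0 → 25 °C
Reagents that add atoms: none
Why: Fluoride cleavage of the last silyl ether under buffered conditions that the methylene lactone, furanone and ester should tolerate (standard desilylation).

**Compound list**

1 | 3-bromofuran | Brc1ccoc1 | starting material
2 | 3-bromo-2-methylfuran | Cc1occc1Br | intermediate
3 | 1,1,3,3-tetrabromoacetone | BrC(Br)C(=O)C(Br)Br | starting material
4 | rac-2,4,7-tribromo-1-methyl-8-oxabicyclo[3.2.1]oct-6-en-3-one (C–Br epimers; formed in situ) | C[C@@]12C(Br)C(=O)C(Br)[C@@H](C=C1Br)O2 | intermediate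
5 | rac-(1R,5S)-7-bromo-1-methyl-8-oxabicyclo[3.2.1]oct-6-en-3-one | C[C@@]12CC(=O)C[C@@H](C=C1Br)O2 | intermediate
6 | rac-7-bromo-4-[(dimethylamino)methyl]-1-methyl-8-oxabicyclo[3.2.1]oct-6-en-3-one, aminomethyl group axial (formed in situ) | C[C@@]12CC(=O)[C@H](CN(C)C)[C@@H](C=C1Br)O2 | intermediate
7 | trimethylammonium iodide of 6 (formed in situ) | C[C@@]12CC(=O)[C@H](C[N+](C)(C)C)[C@@H](C=C1Br)O2.[I-] | intermediate
8 | rac-7-bromo-1-methyl-4-methylidene-8-oxabicyclo[3.2.1]oct-6-en-3-one | C[C@@]12CC(=O)C(=C)[C@@H](C=C1Br)O2 | intermediate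
9 | (4S)-2,2-dimethyl-1,3-dioxolane-4-carbaldehyde ((S)-glyceraldehyde acetonide) | O=C[C@@H]1COC(C)(C)O1 | starting material
10 | methyl acrylate | C=CC(=O)OC | starting material
11 | methyl 2-{[(4S)-2,2-dimethyl-1,3-dioxolan-4-yl](hydroxy)methyl}prop-2-enoate (carbinol epimers) | COC(=O)C(=C)C(O)[C@@H]1COC(C)(C)O1 | intermediate
12 | methyl (2Z)-2-(bromomethyl)-3-[(4R)-2,2-dimethyl-1,3-dioxolan-4-yl]prop-2-enoate | COC(=O)C(/CBr)=C/[C@@H]1COC(C)(C)O1 | intermediate
13 | methyl (2Z,4R)-2-(bromomethyl)-4,5-dihydroxypent-2-enoate | COC(=O)C(/CBr)=C/[C@@H](O)CO | intermediate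
14 | methyl (2Z,4R)-2-(bromomethyl)-4,5-bis(triethylsilyloxy)pent-2-enoate | COC(=O)C(/CBr)=C/[C@@H](O[Si](CC)(CC)CC)CO[Si](CC)(CC)CC | intermediate
15 | methyl (2Z,4R)-2-(bromomethyl)-5-oxo-4-(triethylsilyloxy)pent-2-enoate (C5 aldehyde, C6 stereocentre, C7=C11, C13 bromide) | COC(=O)C(/CBr)=C/[C@@H](O[Si](CC)(CC)CC)C=O | intermediate
16 | rac-7-bromo-4-(iodomethyl)-1-methyl-3-(trimethylsilyloxy)-8-oxabicyclo[3.2.1]octa-3,6-diene (formed in situ) | C[C@@]12CC(O[Si](C)(C)C)=C(CI)[C@@H](C=C1Br)O2 | intermediate
17 | aldol adduct: 10R bicyclic C8 ketone, C4 quaternary with equatorial CH2I (C15) and axial chain C5H(OH)–C6H(OSiEt3)–C7H=C11(CO2Me)–C13H2Br (Z), C5 and C6 as in the target | C[C@@]12CC(=O)[C@](CI)([C@H](O)[C@H](O[Si](CC)(CC)CC)/C=C(\CBr)C(=O)OC)[C@@H](C=C1Br)O2 | intermediate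
18 | 17 with O5 as tert-butyldimethylsilyl ether | C[C@@]12CC(=O)[C@](CI)([C@H](O[Si](C)(C)C(C)(C)C)[C@H](O[Si](CC)(CC)CC)/C=C(\CBr)C(=O)OC)[C@@H](C=C1Br)O2 | intermediate
19 | tricycle: oxabicycle with cis-fused cyclopentane C4–C8, axial C8–OH, C7 bearing C(=CH2)CO2Me cis to O8, O6 and O5; C15 iodide | C[C@@]12C[C@]3(O)[C@@H](C(=C)C(=O)OC)[C@@H](O[Si](CC)(CC)CC)[C@@H](O[Si](C)(C)C(C)(C)C)[C@]3(CI)[C@@H](C=C1Br)O2 | intermediate
20 | 19 with the ester reduced to the C12 allylic alcohol | C[C@@]12C[C@]3(O)[C@@H](C(=C)CO)[C@@H](O[Si](CC)(CC)CC)[C@@H](O[Si](C)(C)C(C)(C)C)[C@]3(CI)[C@@H](C=C1Br)O2 | intermediate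
21 | fragmentation precursor: tricyclic C8 tertiary alcohol, C15 iodide, 5-OSiMe2tBu, 6-OSiEt3, 12-OSiEt3, C1 vinyl bromide | C[C@@]12C[C@]3(O)[C@@H](C(=C)CO[Si](CC)(CC)CC)[C@@H](O[Si](CC)(CC)CC)[C@@H](O[Si](C)(C)C(C)(C)C)[C@]3(CI)[C@@H](C=C1Br)O2 | intermediate
22 | fragmentation product: 3,10-ether-bridged cyclodeca-1-ene with C8 ketone and C4=C15 methylene, silyl ethers as in 21 | C[C@@]12CC(=O)[C@@H](C(=C)CO[Si](CC)(CC)CC)[C@@H](O[Si](CC)(CC)CC)[C@@H](O[Si](C)(C)C(C)(C)C)C(=C)[C@@H](C=C1Br)O2 | intermediate
23 | (8R)-alcohol from 22 | C[C@@]12C[C@@H](O)[C@@H](C(=C)CO[Si](CC)(CC)CC)[C@@H](O[Si](CC)(CC)CC)[C@@H](O[Si](C)(C)C(C)(C)C)C(=C)[C@@H](C=C1Br)O2 | intermediate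
24 | C8 2-methylpropanoate of 23 | C[C@@]12C[C@@H](OC(=O)C(C)C)[C@@H](C(=C)CO[Si](CC)(CC)CC)[C@@H](O[Si](CC)(CC)CC)[C@@H](O[Si](C)(C)C(C)(C)C)C(=C)[C@@H](C=C1Br)O2 | intermediate
25 | C1 pinacol boronate from 24 | C[C@@]12C[C@@H](OC(=O)C(C)C)[C@@H](C(=C)CO[Si](CC)(CC)CC)[C@@H](O[Si](CC)(CC)CC)[C@@H](O[Si](C)(C)C(C)(C)C)C(=C)[C@@H](C=C1B3OC(C)(C)C(C)(C)O3)O2 | intermediate
26 | C1 ketone (dihydrofuran-3-one) | C[C@@]12C[C@@H](OC(=O)C(C)C)[C@@H](C(=C)CO[Si](CC)(CC)CC)[C@@H](O[Si](CC)(CC)CC)[C@@H](O[Si](C)(C)C(C)(C)C)C(=C)[C@@H](CC1=O)O2 | intermediate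
27 | C1 trimethylsilyl enol ether of 26 (formed in situ) | C[C@@]12C[C@@H](OC(=O)C(C)C)[C@@H](C(=C)CO[Si](CC)(CC)CC)[C@@H](O[Si](CC)(CC)CC)[C@@H](O[Si](C)(C)C(C)(C)C)C(=C)[C@@H](C=C1O[Si](C)(C)C)O2 | intermediate
28 | 3(2H)-furanone with three silyl ethers | C[C@@]12C[C@@H](OC(=O)C(C)C)[C@@H](C(=C)CO[Si](CC)(CC)CC)[C@@H](O[Si](CC)(CC)CC)[C@@H](O[Si](C)(C)C(C)(C)C)C(=C)C(=CC1=O)O2 | intermediate
29 | C6,C12 diol, O5 silylated | C[C@@]12C[C@@H](OC(=O)C(C)C)[C@@H](C(=C)CO)[C@@H](O)[C@@H](O[Si](C)(C)C(C)(C)C)C(=C)C(=CC1=O)O2 | intermediate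
30 | C12 enal with free C6 hydroxyl (formed in situ) | C[C@@]12C[C@@H](OC(=O)C(C)C)[C@@H](C(=C)C=O)[C@@H](O)[C@@H](O[Si](C)(C)C(C)(C)C)C(=C)C(=CC1=O)O2 | intermediate
31 | C12 lactol (formed in situ; lactol carbon epimers) | C[C@@]12C[C@@H](OC(=O)C(C)C)[C@H]3C(=C)C(O)O[C@H]3[C@@H](O[Si](C)(C)C(C)(C)C)C(=C)C(=CC1=O)O2 | intermediate
32 | O5-tert-butyldimethylsilyl ether of the target | C[C@@]12C[C@@H](OC(=O)C(C)C)[C@H]3C(=C)C(=O)O[C@H]3[C@@H](O[Si](C)(C)C(C)(C)C)C(=C)C(=CC1=O)O2 | intermediate
33 | CNP0384113.1: (5S,6R,7R,8R,10R)-5-hydroxy-1-oxo-3,10-epoxygermacra-2,4(15),11(13)-trien-12,6-olid-8-yl 2-methylpropanoate | C[C@@]12C[C@@H](OC(=O)C(C)C)[C@H]3C(=C)C(=O)O[C@H]3[C@@H](O)C(=C)C(=CC1=O)O2 | target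

**Step count and risks**

Total step count: 22. Longest linear sequence: 19 steps (steps 4 to 22, from 9 and 10); the bicyclic branch from 1 is 17 steps (steps 1 to 3 and 9 to 22).

The three steps most likely to fail:

Step 9. The tetrasubstituted silyl enol ether may add too slowly to the hindered aldehyde complex, BF3 may open the oxygen bridge by β-elimination from the enol ether, or the aldehyde may lose its facial bias so that C5 epimers form. Fallback, from 8 and 15: the iodide conjugate addition is run with Et2AlI in CH2Cl2 at −78 °C and the aluminium enolate is trapped by 15 (slight excess) in a closed, chair-like aldol. This more forceful C–C bond formation is expected to give, for the wanted enantiomer of 8, mainly the C5 epimer of 17 F1, which is separated from the adduct of the other enantiomer. Dess–Martin oxidation then gives the β-diketone F2. Zn(BH4)2 in Et2O at −78 °C reduces the acyclic α-silyloxy ketone under chelation to both carbonyl oxygens, with hydride coming from the iodomethyl side, and the route is rejoined at 17.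

Step 14. The alkoxide may displace iodide to close an oxetane instead of fragmenting, or the base may epimerise C7 or eliminate the C6 silyloxy group from the newly formed β-silyloxy ketone. Fallback, from 8: a base-free oxidative cleavage of the same bond with tin as the leaving group on C15. Bu3SnLi in THF at −78 °C adds to C15 and Me3SiCl traps the enolate as the stannylmethyl silyl enol ether F3. The conditions of steps 9 to 13 then give in turn the stannyl aldol F4, its tert-butyldimethylsilyl ether F5, the cyclopentanol ester F6, the diol F7 and the γ-stannyl tertiary alcohol F8. Pb(OAc)4 in CH2Cl2 at 0 °C fragments F8 through the lead alkoxide (C4–C8 cleavage with loss of the stannyl group from C15), the known oxidative fragmentation of γ-hydroxy stannanes, and the route is rejoined at 22.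

Step 15. Facial selectivity may be poor if the ten-membered ring adopts a conformer that exposes the inner face of the C8 carbonyl, so that the C8 epimer forms. Fallback, from 22: if reduction delivers mainly the C8 epimer of 23 F9, this alcohol is esterified with inversion in a Mitsunobu reaction with 2-methylpropanoic acid (PPh3, diisopropyl azodicarboxylate, toluene, 0 °C), and the route is rejoined at 24.

**Further compounds**

F1 | step 9 | C5 epimer of aldol adduct 17 | C[C@@]12CC(=O)[C@](CI)([C@@H](O)[C@H](O[Si](CC)(CC)CC)/C=C(\CBr)C(=O)OC)[C@@H](C=C1Br)O2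
F2 | step 9 | β-diketone (C5 ketone) from F1 | C[C@@]12CC(=O)[C@](CI)(C(=O)[C@H](O[Si](CC)(CC)CC)/C=C(\CBr)C(=O)OC)[C@@H](C=C1Br)O2
F3 | step 14 | rac-7-bromo-1-methyl-4-[(tributylstannyl)methyl]-3-(trimethylsilyloxy)-8-oxabicyclo[3.2.1]octa-3,6-diene | C[C@@]12CC(O[Si](C)(C)C)=C(C[Sn](CCCC)(CCCC)CCCC)[C@@H](C=C1Br)O2
F4 | step 14 | stannyl analogue of 17 (CH2SnBu3 on C4) | C[C@@]12CC(=O)[C@](C[Sn](CCCC)(CCCC)CCCC)([C@H](O)[C@H](O[Si](CC)(CC)CC)/C=C(\CBr)C(=O)OC)[C@@H](C=C1Br)O2
F5 | step 14 | stannyl analogue of 18 | C[C@@]12CC(=O)[C@](C[Sn](CCCC)(CCCC)CCCC)([C@H](O[Si](C)(C)C(C)(C)C)[C@H](O[Si](CC)(CC)CC)/C=C(\CBr)C(=O)OC)[C@@H](C=C1Br)O2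
F6 | step 14 | stannyl analogue of 19 | C[C@@]12C[C@]3(O)[C@@H](C(=C)C(=O)OC)[C@@H](O[Si](CC)(CC)CC)[C@@H](O[Si](C)(C)C(C)(C)C)[C@]3(C[Sn](CCCC)(CCCC)CCCC)[C@@H](C=C1Br)O2
F7 | step 14 | stannyl analogue of 20 | C[C@@]12C[C@]3(O)[C@@H](C(=C)CO)[C@@H](O[Si](CC)(CC)CC)[C@@H](O[Si](C)(C)C(C)(C)C)[C@]3(C[Sn](CCCC)(CCCC)CCCC)[C@@H](C=C1Br)O2
F8 | step 14 | stannyl analogue of 21 (γ-stannyl tertiary alcohol) | C[C@@]12C[C@]3(O)[C@@H](C(=C)CO[Si](CC)(CC)CC)[C@@H](O[Si](CC)(CC)CC)[C@@H](O[Si](C)(C)C(C)(C)C)[C@]3(C[Sn](CCCC)(CCCC)CCCC)[C@@H](C=C1Br)O2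
F9 | step 15 | C8 epimer of alcohol 23 | C[C@@]12C[C@H](O)[C@@H](C(=C)CO[Si](CC)(CC)CC)[C@@H](O[Si](CC)(CC)CC)[C@@H](O[Si](C)(C)C(C)(C)C)C(=C)[C@@H](C=C1Br)O2
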